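**Retrosynthetic overview**

1. Target ⇐ its O3 triethylsilyl ether ⇐ one-flask C6–C7 ring closure and lactonisation of an acyclic (4Z)-enal: the C7=C11 π bond, as a 2-(ethoxycarbonyl)allyl nucleophile, attacks C6, the double bond moves to C11=C13, and O6 then closes onto C12.
2. The allyl nucleophile comes from a C7–C8 vinyl oxirane by acylative palladium ionisation, which also puts the angelate on O8; the oxirane comes from Shi epoxidation of a dienoate made by Horner–Wadsworth–Emmons olefination of a C8 aldehyde.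
3. C8 aldehyde ⇐ ozonolysis of a nerol-derived chain; C3–C4 bond ⇐ Felkin addition of a (Z)-alkenyllithium (from but-2-yn-1-ol) to 2,3-epoxyneral; C1–C2 oxirane ⇐ Sharpless epoxidation of nerol.
4. Ring order: C1–C2 oxirane first (step 1); ten-membered carbocycle and γ-lactone together in the key step (step 9).

Assumption: heliangolide-type locants are used for this irregular skeleton (C1 = oxirane carbon bearing CH3, C2 = oxirane CH, C3 = carbinol, C4(CH3)=C5, C6 = lactone O–CH, C7, C8 = angelate carbon, C9, C10, C11=C13, C12 = lactone C=O), so the target is (1S,2R,3R,4Z,6S,7R,8R); its biosynthesis is presumed costunolide-like (C6–C7 ring closure leaving the C11=C13 ene, O6-to-C12 lactonisation, oxirane by oxygen transfer to a Z-alkene).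

**Route**

Step 1
Reactants: 1 nerol
Product: 2 (2R,3S)-2,3-epoxynerol
Conditions: Ti(OiPr)4 (10 mol %), D-(−)-diethyl tartrate (12 mol %), t-BuOOH, 4 Å MS, CH2Cl2, −20 °C
Reagents that add atoms: tert-butyl hydroperoxide CC(C)(C)OO
Why: Sharpless asymmetric epoxidation of the primary Z-allylic alcohol, in which the D-(−)-tartrate/Ti(OiPr)4 catalyst delivers oxygen to the face that gives the (2R,3S) cis-oxirane (C1 S, C2 R in target locants) and leaves the isolated isopropylidene alkene untouched.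

Step 2
Reactants: 2 (2R,3S)-2,3-epoxynerol
Product: 3 (2S,3S)-2,3-epoxyneral
Conditions: PhI(OAc)2, TEMPO (10 mol %), CH2Cl2, 23 °C
Reagents that add atoms: none
Why: Oxoammonium (TEMPO/PhI(OAc)2) oxidation stops at the aldehyde under near-neutral conditions, so the α-oxirane stereocentre is neither epimerised nor opened (the descriptor changes only through CIP priorities).

Step 3
Reactants: 4 but-2-yn-1-ol
Product: 5 (Z)-3-iodobut-2-en-1-ol
Conditions: NaAlH2(OCH2CH2OCH3)2, THF, 0 → 23 °C; then I2, THF, −78 → 0 °C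
Reagents that add atoms: iodine II
Why: Alkoxide-directed trans-hydroalumination places aluminium on C3 in a five-membered alanate, and iodinolysis with retention gives only the Z-iodoalkene, the source of the 4Z geometry.

Step 4
Reactants: 3 (2S,3S)-2,3-epoxyneral; 5 (Z)-3-iodobut-2-en-1-ol
Product: 8 (2R,3S)-3-methyl-3-(4-methylpent-3-en-1-yl)-2-[(1R,2Z)-2-methyl-1,4-bis(triethylsilyloxy)but-2-en-1-yl]oxirane, via lithium (E)-3-lithiobut-2-en-1-olate 6 (not isolated), via dilithium dialkoxide 7 (not isolated)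
Conditions: 5, n-BuLi (1 equiv) then t-BuLi (2 equiv), Et2O, −78 °C; 3, −78 °C; then Et3SiOTf (2.4 equiv), −78 → 0 °C
Reagents that add atoms: triethylsilyl trifluoromethanesulfonate CC[Si](CC)(CC)OS(=O)(=O)C(F)(F)F
Why: Iodine–lithium exchange retains the Z geometry, and the alkenyllithium adds to the α,β-epoxy aldehyde in the Felkin–Anh sense (anti to the oxirane C–O bond, past the oxirane H) to set 3R, erythro to the oxirane, before both lithium alkoxides are silylated in the same flask.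

Step 5
Reactants: 8 bis(triethylsilyl) ether from step 4
Product: 9 3-{(2S,3R)-2-methyl-3-[(1R,2Z)-2-methyl-1,4-bis(triethylsilyloxy)but-2-en-1-yl]oxiran-2-yl}propanal
Conditions: O3 (1 equiv), CH2Cl2, −78 °C; then PPh3, −78 → 23 °C
Reagents that add atoms: ozone [O-][O+]=O
Why: Chemoselective ozonolysis, because the electron-rich isopropylidene alkene reacts much faster than the C4=C5 alkene, which is deactivated by two allylic silyloxy groups (as in the 6,7-selective ozonolysis of geranyl acetate).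

Step 6
Reactants: 9 aldehyde from step 5; 10 ethyl 2-[(diethoxyphosphoryl)methyl]prop-2-enoate
Product: 11 ethyl (3E)-2-methylidene-6-{(2S,3R)-2-methyl-3-[(1R,2Z)-2-methyl-1,4-bis(triethylsilyloxy)but-2-en-1-yl]oxiran-2-yl}hex-3-enoate
Conditions: 10, NaN(SiMe3)2, THF, −78 °C; then 9, −78 → 0 °C
Reagents that add atoms: none
Why: Horner–Wadsworth–Emmons olefination through the phosphonate α-carbanion gives the E-configured 2-(ethoxycarbonyl)-1,3-diene, which is carried on at once because such dienes dimerise on standing.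

Step 7
Reactants: 11 dienoate from step 6
Product: 12 ethyl 2-[(2R,3R)-3-(2-{(2S,3R)-2-methyl-3-[(1R,2Z)-2-methyl-1,4-bis(triethylsilyloxy)but-2-en-1-yl]oxiran-2-yl}ethyl)oxiran-2-yl]prop-2-enoate
Conditions: D-fructose-derived Shi ketone (30 mol %), Oxone (2KHSO5·KHSO4·K2SO4), K2CO3, Bu4NHSO4, MeCN/CH2(OMe)2/aq. buffer (pH 10.5), 0 °C
Reagents that add atoms: potassium peroxymonosulfate [K+].[O-]S(=O)(=O)OO
Why: Shi asymmetric epoxidation, in which the dioxirane attacks the distal E-disubstituted alkene of the dienoate (not the acrylate alkene, nor the hindered bis-allylically oxygenated C4=C5 alkene) through the spiro transition state that gives the (7R,8R) trans-oxirane, as for (R,R)-trans-β-methylstyrene oxide, and so fixes C8.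

Step 8
Reactants: 12 vinyl oxirane from step 7
Product: 13 ethyl 2-[(2R,3R)-3-(2-{(2S,3R)-2-methyl-3-[(1R,2Z)-2-methyl-4-oxo-1-(triethylsilyloxy)but-2-en-1-yl]oxiran-2-yl}ethyl)oxiran-2-yl]prop-2-enoate
Conditions: (COCl)2, DMSO, CH2Cl2, −78 → −40 °C; then i-Pr2NEt, −78 → −20 °C
Reagents that add atoms: none
Why: Under Swern conditions the chlorosulfonium ion desilylates and oxidises only the primary allylic triethylsilyl ether (the secondary one stays), giving the (4Z)-enal directly, while the hindered amine and low temperature preserve the Z geometry.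

Step 9
Reactants: 13 (4Z)-enal from step 8; 14 angelic anhydride
Product: 18 O3-triethylsilyl macrolide (1S,2R,3R,4Z,6S,7R,8R) with cis-fused α-methylene-γ-lactone, via bis-angelate enal 15 (not isolated), via allyl(ethyl)zinc 16 (not isolated), via ethylzinc alkoxide 17 (not isolated)
Conditions: 14 (1.05 equiv), Pd(PPh3)4 (10 mol %), THF, 0 °C (0.05 M); then slow addition (10 h) to Et2Zn (3 equiv), THF, 23 °C (final 2 mM); aq. NH4Cl
Reagents that add atoms: none
Why: Proposed new method: zerovalent palladium ionises the vinyl oxirane at C7, the freed O8 alkoxide is acylated by the anhydride and angelate returns at C13 to give 15 (closest known: palladium-catalysed 1,4-opening of diene monoepoxides by carboxylates); renewed ionisation of the primary allylic angelate and transmetalation with Et2Zn (Tamaru-type umpolung allylation, known to close ten-membered germacrene rings onto enals) gives allylzinc 16, whose C7 adds to the C6 aldehyde through a chair transition state with C8 axial (C8 cis to CH2Zn, hence 6,7-cis), C8–H inside and the C8–C9 bond anti to the forming bond with the C8–O bond not anti (hence 7R and 6S), after which zinc alkoxide 17 closes onto the ethyl ester (Dreiding–Schmidt-type lactonisation).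

Step 10
Reactants: 18 O3-triethylsilyl macrolide from step 9
Product: 19 target CNP0500828.1 (1S,2R,3R,4Z,6S,7R,8R)
Conditions: Et3N·3HF, MeCN, 0 → 23 °C
Reagents that add atoms: none
Why: Buffered fluoride desilylation of the secondary triethylsilyl ether creates no stereocentre and leaves the oxirane, the α-methylene lactone and the angelate intact.

**Compound list**

1 | nerol, (2Z)-3,7-dimethylocta-2,6-dien-1-ol | CC(C)=CCC/C(C)=C\CO | starting material
2 | (2R,3S)-2,3-epoxynerol, [(2R,3S)-3-methyl-3-(4-methylpent-3-en-1-yl)oxiran-2-yl]methanol | OC[C@H]1O[C@@]1(C)CCC=C(C)C | intermediate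
3 | (2S,3S)-2,3-epoxyneral, (2S,3S)-3-methyl-3-(4-methylpent-3-en-1-yl)oxirane-2-carbaldehyde | O=C[C@H]1O[C@@]1(C)CCC=C(C)C | intermediate
4 | but-2-yn-1-ol | CC#CCO | starting material
5 | (Z)-3-iodobut-2-en-1-ol | C/C(I)=C/CO | intermediate
6 | lithium (E)-3-lithiobut-2-en-1-olate | C/C([Li])=C/CO[Li] | intermediate
7 | dilithium dialkoxide of the (3R)-adduct of 6 and 3 | [Li]OC/C=C(/C)[C@@H](O[Li])[C@H]1O[C@@]1(C)CCC=C(C)C | intermediate
8 | (2R,3S)-3-methyl-3-(4-methylpent-3-en-1-yl)-2-[(1R,2Z)-2-methyl-1,4-bis(triethylsilyloxy)but-2-en-1-yl]oxirane | CC[Si](CC)(CC)OC/C=C(/C)[C@@H](O[Si](CC)(CC)CC)[C@H]1O[C@@]1(C)CCC=C(C)C | intermediate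
9 | 3-{(2S,3R)-2-methyl-3-[(1R,2Z)-2-methyl-1,4-bis(triethylsilyloxy)but-2-en-1-yl]oxiran-2-yl}propanal (C8 aldehyde) | CC[Si](CC)(CC)OC/C=C(/C)[C@@H](O[Si](CC)(CC)CC)[C@H]1O[C@@]1(C)CCC=O | intermediate
10 | ethyl 2-[(diethoxyphosphoryl)methyl]prop-2-enoate | C=C(CP(=O)(OCC)OCC)C(=O)OCC | starting material
11 | ethyl (3E)-2-methylidene-6-{(2S,3R)-2-methyl-3-[(1R,2Z)-2-methyl-1,4-bis(triethylsilyloxy)but-2-en-1-yl]oxiran-2-yl}hex-3-enoate | CC[Si](CC)(CC)OC/C=C(/C)[C@@H](O[Si](CC)(CC)CC)[C@H]1O[C@@]1(C)CC/C=C/C(=C)C(=O)OCC | intermediate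
12 | (7R,8R)-vinyl oxirane: ethyl 2-[(2R,3R)-3-(2-{(2S,3R)-2-methyl-3-[(1R,2Z)-2-methyl-1,4-bis(triethylsilyloxy)but-2-en-1-yl]oxiran-2-yl}ethyl)oxiran-2-yl]prop-2-enoate | CC[Si](CC)(CC)OC/C=C(/C)[C@@H](O[Si](CC)(CC)CC)[C@H]1O[C@@]1(C)CC[C@H]2O[C@@H]2C(=C)C(=O)OCC | intermediate
13 | (4Z)-enal: ethyl 2-[(2R,3R)-3-(2-{(2S,3R)-2-methyl-3-[(1R,2Z)-2-methyl-4-oxo-1-(triethylsilyloxy)but-2-en-1-yl]oxiran-2-yl}ethyl)oxiran-2-yl]prop-2-enoate | O=C/C=C(/C)[C@@H](O[Si](CC)(CC)CC)[C@H]1O[C@@]1(C)CC[C@H]2O[C@@H]2C(=C)C(=O)OCC | intermediate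
14 | angelic anhydride, (Z)-2-methylbut-2-enoic anhydride | C/C=C(/C)C(=O)OC(=O)/C(C)=C\C | starting material
15 | bis-angelate enal: ethyl (2E,4R)-4-angeloyloxy-2-(angeloyloxymethyl)-6-{(2S,3R)-2-methyl-3-[(1R,2Z)-2-methyl-4-oxo-1-(triethylsilyloxy)but-2-en-1-yl]oxiran-2-yl}hex-2-enoate | O=C/C=C(/C)[C@@H](O[Si](CC)(CC)CC)[C@H]1O[C@@]1(C)CC[C@@H](OC(=O)/C(C)=C\C)/C=C(/C(=O)OCC)COC(=O)/C(C)=C\C | intermediate
16 | allyl(ethyl)zinc from 15 (EtZn–CH2 at C13, C8 cis to CH2Zn, 8R angelate kept) | O=C/C=C(/C)[C@@H](O[Si](CC)(CC)CC)[C@H]1O[C@@]1(C)CC[C@@H](OC(=O)/C(C)=C\C)/C=C(/C(=O)OCC)C[Zn]CC | intermediate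
17 | ethylzinc alkoxide of the (6S,7R,8R) ten-membered hydroxy ester (O6–ZnEt, C11=C13 acrylate ethyl ester on C7) | CCOC(=O)C(=C)[C@H]1[C@@H](O[Zn]CC)/C=C(/C)[C@@H](O[Si](CC)(CC)CC)[C@H]2O[C@@]2(C)CC[C@H]1OC(=O)/C(C)=C\C | intermediate
18 | O3-triethylsilyl ether of the target macrolide (1S,2R,3R,4Z,6S,7R,8R) | C=C1C(=O)O[C@H]2/C=C(/C)[C@@H](O[Si](CC)(CC)CC)[C@H]3O[C@@]3(C)CC[C@@H](OC(=O)/C(C)=C\C)[C@@H]12 | intermediate
19 | CNP0500828.1 (1S,2R,3R,4Z,6S,7R,8R) | C=C1C(=O)O[C@H]2/C=C(/C)[C@@H](O)[C@H]3O[C@@]3(C)CC[C@@H](OC(=O)/C(C)=C\C)[C@@H]12 | target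

**Step count and risks**

Total step count: 10. Longest linear sequence: 9 (steps 1, 2, 4, 5, 6, 7, 8, 9, 10, from nerol).

Steps most likely to fail:

Step 9 (ring closure). The risks are these:
- Allylzinc 16 carries an acyloxy group on C8 and can collapse to a 2-(ethoxycarbonyl)-1,3-diene by 1,4-elimination.
- Zerovalent palladium may also ionise the secondary C8 angelate.
- The C6/C7 facial preference rests on a transition-state model, not on precedent.
- The (4Z)-enal can isomerise.

Fallback (O8 stays a silyl ether during ring closure and the angelate is added afterwards), setting out from 12 and coming back at 19: Pd(PPh3)4/AcOH in THF gives the 1,4-adduct hydroxy acetate F1. Et3SiOTf/2,6-lutidine gives tris(silyl) ether F2. Swern oxidation as in step 8 gives enal F3. Pd(PPh3)4/Et2Zn under the dilution of step 9 gives bis(silyl) macrolide F4; here the C13 acetate is the only ionisable group and the O8 silyl ether is no leaving group. Et3N·3HF gives diol F5. Angelic anhydride 14 (1.1 equiv)/DMAP then acylates the less hindered O8 (O3 lies between the oxirane and the fully substituted C4) to give 19.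

Step 7 (Shi epoxidation). The risks are competing epoxidation of C4=C5, sluggish reaction of the electron-poor dienoate, and Diels–Alder dimerisation of 11.

Fallback (C8 set by alkyne addition, so steps 6 and 7 are bypassed), setting out from 9 and coming back at 15: ethyl propiolate, Me2Zn and the ProPhenol ligand enantiomer that gives the (8R)-carbinol afford hydroxy ynoate F6. NaAlH2(OCH2CH2OCH3)2 at −72 °C (alkoxide-directed trans-hydroalumination, aluminium on C11 cis to C8) followed by monomeric formaldehyde gives (E)-diol F7. Angelic anhydride 14/DMAP gives bis-angelate F8. Swern oxidation of its primary silyl ether gives 15, which is isolated and then submitted to the Pd(PPh3)4/Et2Zn part of step 9.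

Step 4 (alkenyllithium addition). The risks are incomplete formation or poor solubility of the dilithio species 6 and only modest Felkin selectivity at C3.

Fallback (C3 set by reduction of a ketone), setting out from 5 (with 3) and coming back at 8: Et3SiCl/imidazole converts 5 into silyl ether F9. Its alkenyllithium (t-BuLi, Et2O, −78 °C) adds to 3 to give alcohol F10 as a C3 mixture. Dess–Martin periodinane gives epoxy enone F11. Zn(BH4)2 in Et2O at −30 °C gives (3R)-alcohol F12; zinc chelates the carbonyl and oxirane oxygens and hydride comes from the free face, which is erythro-selective. Et3SiOTf/2,6-lutidine then gives 8.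

Further compounds

F1 | step 9 | hydroxy acetate: ethyl (2E,4R)-2-(acetoxymethyl)-4-hydroxy-hex-2-enoate carrying the C1–C6 segment of 12 (both silyl ethers kept) | CC[Si](CC)(CC)OC/C=C(/C)[C@@H](O[Si](CC)(CC)CC)[C@H]1O[C@@]1(C)CC[C@@H](O)/C=C(/C(=O)OCC)COC(C)=O
F2 | step 9 | tris(silyl) ether: O8-triethylsilyl ether of F1 | CC[Si](CC)(CC)OC/C=C(/C)[C@@H](O[Si](CC)(CC)CC)[C@H]1O[C@@]1(C)CC[C@@H](O[Si](CC)(CC)CC)/C=C(/C(=O)OCC)COC(C)=O
F3 | step 9 | enal: (4Z)-C6 aldehyde from F2 (O3 and O8 silyl ethers, C13 acetate) | O=C/C=C(/C)[C@@H](O[Si](CC)(CC)CC)[C@H]1O[C@@]1(C)CC[C@@H](O[Si](CC)(CC)CC)/C=C(/C(=O)OCC)COC(C)=O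
F4 | step 9 | bis(silyl) macrolide: analogue of 18 with O8–SiEt3 in place of the angelate (same configuration) | C=C1C(=O)O[C@H]2/C=C(/C)[C@@H](O[Si](CC)(CC)CC)[C@H]3O[C@@]3(C)CC[C@@H](O[Si](CC)(CC)CC)[C@@H]12
F5 | step 9 | diol: 8-O-deangeloyl 19 | C=C1C(=O)O[C@H]2/C=C(/C)[C@@H](O)[C@H]3O[C@@]3(C)CC[C@@H](O)[C@@H]12
F6 | step 7 | hydroxy ynoate: ethyl (4R)-4-hydroxy-hex-2-ynoate carrying the C1–C6 segment of 9 | CC[Si](CC)(CC)OC/C=C(/C)[C@@H](O[Si](CC)(CC)CC)[C@H]1O[C@@]1(C)CC[C@@H](O)C#CC(=O)OCC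
F7 | step 7 | (E)-diol: ethyl (2E,4R)-4-hydroxy-2-(hydroxymethyl)-hex-2-enoate carrying the C1–C6 segment of 9 | CC[Si](CC)(CC)OC/C=C(/C)[C@@H](O[Si](CC)(CC)CC)[C@H]1O[C@@]1(C)CC[C@@H](O)/C=C(/C(=O)OCC)CO
F8 | step 7 | bis-angelate: O6-triethylsilyl precursor of 15 (C6 as CH2OSiEt3) | CC[Si](CC)(CC)OC/C=C(/C)[C@@H](O[Si](CC)(CC)CC)[C@H]1O[C@@]1(C)CC[C@@H](OC(=O)/C(C)=C\C)/C=C(/C(=O)OCC)COC(=O)/C(C)=C\C
F9 | step 4 | silyl ether: (Z)-triethyl[(3-iodobut-2-en-1-yl)oxy]silane | C/C(I)=C/CO[Si](CC)(CC)CC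
F10 | step 4 | alcohol: C3-epimeric mixture, O6-triethylsilyl ether with free C3–OH | CC[Si](CC)(CC)OC/C=C(/C)C(O)[C@H]1O[C@@]1(C)CCC=C(C)C
F11 | step 4 | epoxy enone: C3 ketone from F10 | CC[Si](CC)(CC)OC/C=C(/C)C(=O)[C@H]1O[C@@]1(C)CCC=C(C)C
F12 | step 4 | (3R)-alcohol: erythro epoxy alcohol, O6-triethylsilyl ether | CC[Si](CC)(CC)OC/C=C(/C)[C@@H](O)[C@H]1O[C@@]1(C)CCC=C(C)C
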